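In a one-step world each substrate goes straight to its own product, and both routes use the same catalyst and reagent, so those two amounts drop out of the ratio of the rates.

| flask | left-handed substrate | right-handed substrate | reagent | precatalyst | remark | time |
|---|---|---|---|---|---|---|
| blue | 0.084 M | 0.084 M | 0.14 M | 56 µM | run made earlier |  |
| flask | 0.056 M | 0.056 M | 0.140 M | 56 µM |  | 6.0 h |

blue run (percent of the left-handed substrate and right-handed substrate together charged)

| time / min | left-handed product / % | right-handed product / % |
|---|---|---|
| 8.00 | 0.3 | 0.1 |
| 20.0 | 0.7 | 0 |
| 50.0 | 4.9 | 0.8 |
| 120 | 17.3 | 2.9 |

(standard deviation of a reading: 0.3 percentage points)

- catalyst is single-handed; left-handed substrate and right-handed substrate are mirror images of each other, charged as a racemate, each of them at the stated concentration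
- the numbers in the tables scatter with a standard deviation of 0.3 percentage points
- what may be going on: reagent + catalyst + left-handed substrate -> catalyst + left-handed product; reagent + catalyst + right-handed substrate -> catalyst + right-handed product; left-handed substrate <-> right-handed substrate; reagent <-> dormant form; precatalyst -> catalyst
- an excess is below zero if the other one leads

* excess of left-handed product over right-handed product in the product at 20 min
* excess of left-handed product over right-handed product in the product at 6.0 h
* part of the left-handed substrate and right-handed substrate charged together that has reacted at 6.0 h

The blue run at 120 min reads 7.11 for the selectivity factor, the logarithm of the fraction of left-handed substrate not turned into product divided by the same logarithm for the right-handed substrate. Frozen at this reading, it serves the flask, whose substrates start equal, so the early excess is the factor less one over the factor plus one, 75.3 %. For 6.0 h the factor gives no clock, but it ties excess to conversion: in the one-step world the products, counted at any moment, return the same factor.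

The forecast gave 74 % for the early excess, slightly below this reckoning, then 59 % for the excess and 51 % for the part reacted at 6.0 h, adding “Racemisation cannot be excluded from these data”. The flask gives 75.8 %, 64.4 % and 57.0 %.

    reagent + catalyst + left-handed substrate → catalyst + left-handed product (k = 2.20 × 10⁵ M⁻² h⁻¹)
    reagent + catalyst + right-handed substrate → catalyst + right-handed product (k = 30000 M⁻² h⁻¹)
    left-handed substrate ⇌ right-handed substrate (k = 0.120 h⁻¹)
    reagent ⇌ dormant form (K = 0.730, k = 0.260 h⁻¹)
    precatalyst → catalyst (k = 0.210 h⁻¹)

The flask's early excess agrees with the frozen factor, but the flask's products at 6.0 h count to 12.2, above the reading, and the relaxation half-life of the two substrates by their interconversion alone, 2.89 h, lies within that time. A neighbouring flask charged with 0.035 M of reagent reaches a conversion of 19.1 % at 6.0 h and its products then count to 7.77, nearer the reading, with an excess of 73.6 %.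

(All runs were computed for an exercise; scatter was added.)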